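The three phenols are freed last. The C5′ formyl carbon comes from lithiation between the C4′ and C6′ OMOM groups, and the C9–C11 bond is cut as an anti-SN2′ attack of a 2,4,5-trioxygenated benzylcopper on the 7α-picolinate of 11-nordrim-8-en-7-ol.
That allylic alcohol is the Wharton product of the 7α,8α-epoxide of the C7=C8/C9=O enone. The enone comes from a trans-decalone reached by C4 gem-dimethylation, C3 deoxygenation and C5=C6 hydrogenation of an 8-methyl octalindione, with C9 held as its alcohol meanwhile.
Feature used: take C8 and its methyl C12 out of ring B, and the remaining C5–C6–C7–C9–C10 ring is the cyclopentanone of the proline-derived (S)-hydrindenedione. Its methyl-bearing ring-fusion carbon is C10 in the correct configuration and its enone ring is ring A, so C7–C8 and C8–C9 are cut as the insertion of CH–CH3 from diazoethane.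
Ring order: ring A and the arene are bought; ring B is bought five-membered and enlarged to six members in step 1; no other ring is formed.
Key step: step 1

Remark: drimane numbering is used (C11 benzylic carbon on C9, C12 methyl on C8, arene C1′–C6′ with C1′ on C11). C8, and C9 while it is a carbinol, are carried as epimer mixtures and left undefined in the SMILES because both are sp2 again by step 7. Diazoethane is made as a separate dried solution because aqueous KOH would destroy Sc(OTf)3.

Step 1
Reactants: 1 (7aS)-7a-methyl-2,3,7,7a-tetrahydro-1H-indene-1,5(6H)-dione; 2 N-ethyl-N-nitrosourea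
Product: 4 (8aS)-2,8a-dimethyl-3,4,8,8a-tetrahydronaphthalene-1,6(2H,7H)-dione (C8 epimers), via diazoethane 3 (not isolated)
Conditions: 2, 40% aq KOH, toluene, −10 °C, organic layer decanted and dried over KOH pellets; solution added slowly to 1, Sc(OTf)3 (10 mol %), toluene, −78 → −20 °C
Reagents that add atoms: diazoethane 3 (from 2), CC=[N+]=[N-]
Why: Sc(OTf)3 binds the C9 carbonyl, the carbon of diazoethane adds to it, and the oxido-diazonium adduct expels N2 while the antiperiplanar C7 methylene shifts to the new carbon, so that CH(CH3) is inserted between C9 and C7 and the C8–C9 and C7–C8 bonds are formed. The closest known chemistry is the Lewis-acid-catalysed homologation of cycloalkanones with non-stabilised diazoalkanes (Büchner–Curtius–Schlotterbeck reaction, a Tiffeneau–Demjanov-type shift), which on α-quaternary cyclopentanones such as 17-oxo steroids mainly moves the methylene carbon. Ring B is not closed by a cyclisation but grows from five to six members by this 1,2-migration (ring-expansion mode), while ring A is carried through unchanged. C8 is the only new stereocentre; nothing controls it and nothing has to, because it is enolisable and becomes an alkene carbon in step 7, whereas C10 is not touched. The step needs attack at the saturated ketone and not at the enone, which the vinylogous deactivation of the C3 carbonyl and the poor dipolarophilicity of the trisubstituted C4=C5 bond at low temperature should secure, and it needs migration of C7 and not of C10, which follows from the adduct rotamer that keeps the new methyl and the N2 group away from the quaternary centre and so places N2 anti to C7. A second insertion is not expected, since the new ketone lies between a quaternary and a tertiary carbon.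

Step 2
Reactants: 4 (8aS)-2,8a-dimethyl-3,4,8,8a-tetrahydronaphthalene-1,6(2H,7H)-dione
Product: 5 (4aS)-5-hydroxy-4a,6-dimethyl-4,4a,5,6,7,8-hexahydronaphthalen-2(3H)-one (9-hydroxy enone; C8 and C9 epimers)
Conditions: NaBH4 (0.3 equiv), MeOH–CH2Cl2 1:1, −78 °C
Reagents that add atoms: none
Why: Chemoselective borohydride reduction of a saturated ketone beside a conjugated enone, standard for the lower 8a-methyl octalindione homologue: the unconjugated C9 carbonyl is the more electrophilic one, hydride should arrive on the α face anti to the C10 methyl to give mainly the 9β-alcohol, and an alcohol is preferred to an acetal as the mask because a carbonyl between a quaternary and a tertiary carbon acetalises too slowly to compete with the enone.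

Step 3
Reactants: 5 9-hydroxy enone
Product: 7 (4aS)-5-hydroxy-1,1,4a,6-tetramethyl-3,4,4a,5,6,7-hexahydronaphthalen-2(1H)-one, via 4-methyl enone 6 (not isolated)
Conditions: t-BuOK (3.5 equiv), MeI (excess), t-BuOH, 25 °C
Reagents that add atoms: iodomethane, CI
Why: Deconjugative α,α-dialkylation of an enone through its extended dienolate (the classical 4,4-dimethylation of 3-oxo-4-ene steroids, which tolerates free hydroxyl groups): both methyl groups enter at C4, the alkene moves to C5=C6, no stereocentre is created, and the crowded C9 alkoxide is a much poorer nucleophile toward MeI than the dienolate carbon.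

Step 4
Reactants: 7 4,4-dimethyl-5-en-3-one
Product: 9 (8aS)-2,5,5,8a-tetramethyl-1,2,3,5,6,7,8,8a-octahydronaphthalen-1-ol, via C3 hydrazone 8 (not isolated)
Conditions: N2H4·H2O, KOH, diethylene glycol, 130 °C, then distillation to 200 °C
Reagents that add atoms: none
Why: Wolff–Kishner reduction in the Huang-Minlon procedure: the C3 hydrazone loses N2 under hot KOH to leave CH2, the C5=C6 bond cannot move into conjugation because C4 and C10 are quaternary, and the free alcohol is inert to these conditions.

Step 5
Reactants: 9 octalinol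
Product: 10 (4aS,8aS)-2,5,5,8a-tetramethyldecahydronaphthalen-1-ol (trans-decalinol; C8 and C9 epimers)
Conditions: H2 (3 atm), PtO2, AcOH, 25 °C
Reagents that add atoms: none
Why: Heterogeneous catalytic hydrogenation: the β face of C5=C6 is covered by the C10 methyl and the β-methyl on C4, so the alkene should bind the catalyst by its α face and receive 5α-H, which sets C5 (S) and the trans ring fusion.

Step 6
Reactants: 10 trans-decalinol
Product: 11 (4aS,8aS)-2,5,5,8a-tetramethyloctahydronaphthalen-1(2H)-one (C8 epimers)
Conditions: Dess–Martin periodinane, CH2Cl2, 25 °C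
Reagents that add atoms: none
Why: Dess–Martin oxidation of a hindered secondary alcohol, which is helped by relief of strain, restores the C9 ketone and merges the C9 epimers without touching C5 or C10.

Step 7
Reactants: 11 trans-decalone
Product: 13 (4aS,8aS)-2,5,5,8a-tetramethyl-4a,5,6,7,8,8a-hexahydronaphthalen-1(4H)-one, via trimethylsilyl enol ether 12 (not isolated)
Conditions: TMSOTf, Et3N, CH2Cl2, 0 → 25 °C; pentane, filtration, evaporation; Pd(OAc)2 (10 mol %), O2 (1 atm), DMSO, 40 °C
Reagents that add atoms: none
Why: Saegusa–Ito dehydrogenation in its aerobic catalytic form: the ketone can enolise only toward C8 because C10 is quaternary, so a single silyl enol ether forms, and β-hydride elimination from the palladium enolate toward C7 gives the conjugated endocyclic C7=C8 enone, the more stable isomer into which any exocyclic methylene ketone is drawn by palladium hydride re-addition.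

Step 8
Reactants: 13 C7=C8 enone
Product: 14 7α,8α-epoxy-11-nordriman-9-one
Conditions: 30% aq H2O2, NaOH, MeOH, 0 → 25 °C
Reagents that add atoms: hydrogen peroxide, OO
Why: Weitz–Scheffer nucleophilic epoxidation: hydroperoxide adds to C7 along the axial trajectory on the α face, anti to the C10 methyl, and the enolate closes on the same face, which sets C7 and C8 as the 7α,8α-epoxide.

Step 9
Reactants: 14 epoxy ketone
Product: 16 (2R,4aR,8aS)-3,4a,8,8-tetramethyl-1,2,4a,5,6,7,8,8a-octahydronaphthalen-2-ol (11-nordrim-8-en-7α-ol), via epoxy hydrazone 15 (not isolated)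
Conditions: N2H4·H2O (5 equiv), AcOH (0.5 equiv), MeOH, 0 → 25 °C
Reagents that add atoms: none
Why: Wharton transposition: the epoxy hydrazone opens to a vinyldiazene that loses N2, so C9 becomes an alkene CH, the double bond lands at C8=C9, and the C7–O bond is never broken, which hands the α configuration of the epoxide on to the 7α-alcohol.

Step 10
Reactants: 16 11-nordrim-8-en-7α-ol
Product: 17 11-nordrim-8-en-7α-yl pyridine-2-carboxylate
Conditions: picolinic acid, DCC, DMAP (10 mol %), CH2Cl2, 25 °C
Reagents that add atoms: picolinic acid, OC(=O)c1ccccn1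
Why: Steglich esterification of the secondary allylic alcohol takes place at oxygen and so keeps the 7α configuration while installing a chelating leaving group.

Step 11
Reactants: 18 2,4,5-trihydroxybenzaldehyde
Product: 19 2,4,5-tris(methoxymethoxy)benzaldehyde
Conditions: MOMCl (4.5 equiv), i-Pr2NEt (6 equiv), CH2Cl2, 0 °C → reflux, N2
Reagents that add atoms: chloromethyl methyl ether, COCCl
Why: Williamson-type O-alkylation of the three phenols with an α-chloro ether; MOM ethers are chosen since they survive organomagnesium, organocopper and organolithium reagents and later direct the lithiation.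

Step 12
Reactants: 19 tris-MOM aldehyde
Product: 20 [2,4,5-tris(methoxymethoxy)phenyl]methanol
Conditions: NaBH4, MeOH, 0 °C
Reagents that add atoms: none
Why: Borohydride reduction of an aromatic aldehyde to the benzylic alcohol, to which the acetal-type ethers are inert.

Step 13
Reactants: 20 benzylic alcohol
Product: 22 1-(chloromethyl)-2,4,5-tris(methoxymethoxy)benzene, via benzylic mesylate 21 (not isolated)
Conditions: MsCl, Et3N, CH2Cl2, 0 → 25 °C
Reagents that add atoms: methanesulfonyl chloride, CS(=O)(=O)Cl
Why: Mesylation with in situ displacement by chloride at a very electron-rich benzylic carbon runs under basic conditions, so that no acid reaches the MOM groups, and the labile chloride is used at once.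

Step 14
Reactants: 17 7α-picolinate; 22 benzylic chloride
Product: 25 (5S,9S,10S)-11-[2,4,5-tris(methoxymethoxy)phenyl]drim-7-ene, via benzylic Grignard reagent 23 (not isolated), via benzylcopper reagent 24 (not isolated)
Conditions: 22 (3 equiv), Mg turnings, THF, 0 °C, slow addition; CuBr·SMe2 (3 equiv), THF, −40 °C; 17, −40 → 0 °C; aq NH4Cl
Reagents that add atoms: none
Why: Copper-mediated anti-SN2′ allylic substitution of a picolinate: the magnesium-chelated leaving group sits pseudoaxially on the α face of C7, so the copper reagent must engage C8=C9 from the β face and hands the benzyl group to C9 with shift of the alkene to C7=C8, which sets C9 (S, C11 β, H α), while the one-to-one magnesium-to-copper stoichiometry and the strongly withdrawing leaving group favour γ over α attack.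

Step 15
Reactants: 25 benzyl drimene
Product: 27 2,3,6-tris(methoxymethoxy)-5-[(5S,9S,10S)-drim-7-en-11-yl]benzaldehyde, via aryllithium 26 (not isolated)
Conditions: n-BuLi, TMEDA, THF, −78 → 0 °C; DMF, −78 → 25 °C; H2O
Reagents that add atoms: N,N-dimethylformamide, CN(C)C=O
Why: Directed ortho-metalation followed by formylation: the C5′–H lies between the OMOM groups on C4′ and C6′, whose combined coordination and acidification steer n-BuLi there rather than to C2′ or to the benzylic and allylic positions.

Step 16
Reactants: 27 protected aldehyde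
Product: 28 2,3,6-trihydroxy-5-{[(1S,4aS,8aS)-2,5,5,8a-tetramethyl-1,4,4a,5,6,7,8,8a-octahydronaphthalen-1-yl]methyl}benzaldehyde (target)
Conditions: HCl (1.25 M in MeOH), 0 → 25 °C, argon; aq work-up
Reagents that add atoms: none
Why: Acid-catalysed acetal exchange cleaves the three phenolic MOM ethers, and dilute methanolic HCl at or below room temperature should leave the trisubstituted C7=C8 bond unprotonated, so that neither alkene migration nor closure of the C6′ phenol onto C8 intervenes and no stereocentre is touched.

Compound list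
1 | (7aS)-7a-methyl-2,3,7,7a-tetrahydro-1H-indene-1,5(6H)-dione | C[C@]12CCC(=O)C=C1CCC2=O | starting material
2 | N-ethyl-N-nitrosourea | CCN(N=O)C(N)=O | starting material
3 | diazoethane | CC=[N+]=[N-] | intermediate
4 | (8aS)-2,8a-dimethyl-3,4,8,8a-tetrahydronaphthalene-1,6(2H,7H)-dione (C8 epimers) | C[C@]12CCC(=O)C=C1CCC(C)C2=O | intermediate
5 | (4aS)-5-hydroxy-4a,6-dimethyl-4,4a,5,6,7,8-hexahydronaphthalen-2(3H)-one (C8, C9 epimers) | C[C@]12CCC(=O)C=C1CCC(C)C2O | intermediate
6 | (4aS)-5-hydroxy-1,4a,6-trimethyl-4,4a,5,6,7,8-hexahydronaphthalen-2(3H)-one | C[C@]12CCC(=O)C(C)=C1CCC(C)C2O | intermediate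
7 | (4aS)-5-hydroxy-1,1,4a,6-tetramethyl-3,4,4a,5,6,7-hexahydronaphthalen-2(1H)-one | C[C@]12CCC(=O)C(C)(C)C1=CCC(C)C2O | intermediate
8 | C3 hydrazone of 7 | C[C@]12CCC(=NN)C(C)(C)C1=CCC(C)C2O | intermediate
9 | (8aS)-2,5,5,8a-tetramethyl-1,2,3,5,6,7,8,8a-octahydronaphthalen-1-ol | C[C@]12CCCC(C)(C)C1=CCC(C)C2O | intermediate
10 | (4aS,8aS)-2,5,5,8a-tetramethyldecahydronaphthalen-1-ol (5α-H, 10β-Me) | CC1CC[C@H]2C(C)(C)CCC[C@]2(C)C1O | intermediate
11 | (4aS,8aS)-2,5,5,8a-tetramethyloctahydronaphthalen-1(2H)-one | CC1CC[C@H]2C(C)(C)CCC[C@]2(C)C1=O | intermediate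
12 | C8=C9 trimethylsilyl enol ether of 11 | CC1=C(O[Si](C)(C)C)[C@@]2(C)CCCC(C)(C)[C@@H]2CC1 | intermediate
13 | (4aS,8aS)-2,5,5,8a-tetramethyl-4a,5,6,7,8,8a-hexahydronaphthalen-1(4H)-one | CC1=CC[C@H]2C(C)(C)CCC[C@]2(C)C1=O | intermediate
14 | 7α,8α-epoxy-11-nordriman-9-one | C[C@@]12O[C@@H]1C[C@H]3C(C)(C)CCC[C@]3(C)C2=O | intermediate
15 | C9 hydrazone of 14 | C[C@@]12O[C@@H]1C[C@H]3C(C)(C)CCC[C@]3(C)C2=NN | intermediate
16 | (2R,4aR,8aS)-3,4a,8,8-tetramethyl-1,2,4a,5,6,7,8,8a-octahydronaphthalen-2-ol (11-nordrim-8-en-7α-ol) | CC1=C[C@@]2(C)CCCC(C)(C)[C@@H]2C[C@H]1O | intermediate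
17 | 11-nordrim-8-en-7α-yl pyridine-2-carboxylate | CC1=C[C@@]2(C)CCCC(C)(C)[C@@H]2C[C@H]1OC(=O)c1ccccn1 | intermediate
18 | 2,4,5-trihydroxybenzaldehyde | O=Cc1cc(O)c(O)cc1O | starting material
19 | 2,4,5-tris(methoxymethoxy)benzaldehyde | COCOc1cc(OCOC)c(OCOC)cc1C=O | intermediate
20 | [2,4,5-tris(methoxymethoxy)phenyl]methanol | COCOc1cc(OCOC)c(OCOC)cc1CO | intermediate
21 | 2,4,5-tris(methoxymethoxy)benzyl methanesulfonate | COCOc1cc(OCOC)c(OCOC)cc1COS(C)(=O)=O | intermediate
22 | 1-(chloromethyl)-2,4,5-tris(methoxymethoxy)benzene | COCOc1cc(OCOC)c(OCOC)cc1CCl | intermediate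
23 | 2,4,5-tris(methoxymethoxy)benzylmagnesium chloride | COCOc1cc(OCOC)c(OCOC)cc1C[Mg]Cl | intermediate
24 | 2,4,5-tris(methoxymethoxy)benzylcopper | COCOc1cc(OCOC)c(OCOC)cc1C[Cu] | intermediate
25 | (5S,9S,10S)-11-[2,4,5-tris(methoxymethoxy)phenyl]drim-7-ene | CC1=CC[C@H]2C(C)(C)CCC[C@]2(C)[C@H]1Cc1cc(OCOC)c(OCOC)cc1OCOC | intermediate
26 | C5′-lithio derivative of 25 | CC1=CC[C@H]2C(C)(C)CCC[C@]2(C)[C@H]1Cc1cc(OCOC)c(OCOC)c([Li])c1OCOC | intermediate
27 | 2,3,6-tris(methoxymethoxy)-5-[(5S,9S,10S)-drim-7-en-11-yl]benzaldehyde | CC1=CC[C@H]2C(C)(C)CCC[C@]2(C)[C@H]1Cc1cc(OCOC)c(OCOC)c(C=O)c1OCOC | intermediate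
28 | 2,3,6-trihydroxy-5-{[(1S,4aS,8aS)-2,5,5,8a-tetramethyl-1,4,4a,5,6,7,8,8a-octahydronaphthalen-1-yl]methyl}benzaldehyde | CC1=CC[C@H]2C(C)(C)CCC[C@]2(C)[C@H]1Cc1cc(O)c(O)c(C=O)c1O | target

Total step count: 16. Longest linear sequence: 13 (steps 1–10 and 14–16). The arene branch, steps 11–13, joins at step 14.

Steps most likely to fail

Step 1. Diazoethane may be consumed by the enone, either by dipolar cycloaddition to C4=C5 or by attack at C3. The quaternary C10 may migrate in part, or the adduct may collapse to the spiro-epoxide.
Fallback, from 1 back to 4: a stabilised diazo ester replaces the alkyl diazo compound, and the methyl group is added afterwards.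
- Ethyl diazoacetate with BF3·OEt2 in CH2Cl2 at 0 °C is indifferent to the enone alkene. It is known to insert on the methylene side of α-quaternary cyclopentanones, which should give ethyl (8aS)-8a-methyl-1,6-dioxo-1,2,3,4,6,7,8,8a-octahydronaphthalene-2-carboxylate F1.
- K2CO3 and MeI in acetone methylate only the acidic β-keto ester carbon C8, giving ethyl (8aS)-2,8a-dimethyl-1,6-dioxo-1,2,3,4,6,7,8,8a-octahydronaphthalene-2-carboxylate F2.
- Krapcho dealkoxycarbonylation (LiCl, wet DMSO, 150 °C) then delivers 4.

Step 9. Hydrazone formation at the C9 carbonyl, which is flanked by two fully substituted carbons, may be so slow that hydrazine opens the epoxide at C7 instead.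
Fallback, from 14 back to 16: the transposition is run as a radical fragmentation.
- NaBH4 in MeOH reduces the ketone to 7α,8α-epoxy-11-nordriman-9-ol F3.
- 1,1′-Thiocarbonyldiimidazole with DMAP in hot toluene gives its O-(imidazol-1-ylthiocarbonyl) derivative F4.
- Bu3SnH and AIBN in refluxing toluene generate the C9 radical, which opens the C8–O bond of the oxirane. The resulting C7 alkoxy radical picks up hydrogen to give 16 with the 7α C–O bond intact.

Step 14. The benzyl group may be transferred to C7 (α-substitution). Alternatively, the benzylcopper may dimerise thermally before it can reach the β face of C9, which the C10 methyl shields.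
Fallback, from 13 back to 25 (steps 8–10 and 13 are then not needed): C11 is attached to C9 while C9 is still sp2, and C9–H is delivered from the open α face.
- Me3SiCH2Li with CeCl3 in THF at −78 °C adds to the enone carbonyl to give 9-hydroxy-9-(trimethylsilylmethyl)-11-nordrim-7-ene F5.
- KH in THF completes the Peterson olefination to drima-7,9(11)-diene F6.
- 9-BBN in THF adds to the exocyclic C9=C11 bond from the α face, with boron on C11 and hydrogen on C9α, giving 11-(9-borabicyclo[3.3.1]nonan-9-yl)drim-7-ene F7.
- In parallel, purchased benzene-1,2,4-triol is converted with MOMCl and i-Pr2NEt into 1,2,4-tris(methoxymethoxy)benzene F8. NBS in MeCN then brominates it para to the C2 oxygen, giving 1-bromo-2,4,5-tris(methoxymethoxy)benzene F9.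
- B-alkyl Suzuki–Miyaura coupling of the borane with this bromide (PdCl2(dppf), K3PO4, DMF–H2O, 60 °C) gives 25.

Further compounds
F1 | step 1 | ethyl (8aS)-8a-methyl-1,6-dioxo-1,2,3,4,6,7,8,8a-octahydronaphthalene-2-carboxylate | C[C@]12CCC(=O)C=C1CCC(C(=O)OCC)C2=O
F2 | step 1 | ethyl (8aS)-2,8a-dimethyl-1,6-dioxo-1,2,3,4,6,7,8,8a-octahydronaphthalene-2-carboxylate | C[C@]12CCC(=O)C=C1CCC(C)(C(=O)OCC)C2=O
F3 | step 9 | 7α,8α-epoxy-11-nordriman-9-ol | C[C@@]12O[C@@H]1C[C@H]3C(C)(C)CCC[C@]3(C)C2O
F4 | step 9 | O-(7α,8α-epoxy-11-nordriman-9-yl) 1H-imidazole-1-carbothioate | C[C@@]12O[C@@H]1C[C@H]3C(C)(C)CCC[C@]3(C)C2OC(=S)n1ccnc1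
F5 | step 14 | 9-hydroxy-9-(trimethylsilylmethyl)-11-nordrim-7-ene | CC1=CC[C@H]2C(C)(C)CCC[C@]2(C)C1(O)C[Si](C)(C)C
F6 | step 14 | drima-7,9(11)-diene | CC1=CC[C@H]2C(C)(C)CCC[C@]2(C)C1=C
F7 | step 14 | 11-(9-borabicyclo[3.3.1]nonan-9-yl)drim-7-ene | CC1=CC[C@H]2C(C)(C)CCC[C@]2(C)[C@H]1CB1C2CCCC1CCC2
F8 | step 14 | 1,2,4-tris(methoxymethoxy)benzene | COCOc1ccc(OCOC)c(OCOC)c1
F9 | step 14 | 1-bromo-2,4,5-tris(methoxymethoxy)benzene | COCOc1cc(OCOC)c(OCOC)cc1Br
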